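A direct plan would dress ring A first and close ring C last. 2,4-Dihydroxyacetophenone A1 would go through two rounds of O-allylation and Claisen rearrangement to the 3,5-diallyl ketone A2, and MOM protection and cross-metathesis would give the diprenyl ketone A3.
Aldol condensation of A3 with 4-(methoxymethoxy)benzaldehyde A4 would give chalcone A5, weak base would close ring C to the racemic flavanone A6, a kinetic resolution by asymmetric transfer hydrogenation would leave the (2S)-flavanone A7, and acid would free both phenols.
Its weakest part would be the allylation/Claisen/metathesis sequence: five operations that do no more than place two C5 chains on a benzene ring.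
The second would be the oxa-Michael ring closure that makes O1–C2: it is reversible, would stop at partial conversion and would leave C2 to chance.
The third, least welcome on late material, would be the kinetic resolution: it would discard at least half of the most advanced intermediate and would hinge on stopping at an exact conversion.

**Plan of the new route**
- Bonds cut: first C2–C1' (ring C to ring B), then the two aryl–CH2 bonds of the prenyl groups at C6 and C8. O1–C2 and C2–C3 are never made, since they come with commercial 7-hydroxychromone.
- Ring order: the A/C bicycle is present from the start as a flat, achiral chromone, ring A is dressed on it, and ring B is joined last, in the step that creates C2.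
- Enabling feature: C2 is the β-carbon of the C4 ketone inside ring C and carries only H and ring B. The target is therefore the 1,4-adduct of an aryl group to the C2=C3 bond of a 6,8-diprenylchromone.
- C6 and C8 are the two carbons ortho to the 7-OH, the positions a phenol iodinates, so both prenyl groups come from one diiodide in one twofold coupling.
- Consequences: no allylation/Claisen rounds, no reversible racemic ring closure, no resolution. The single stereocenter is set once, by the catalyst, one step before the end.

Key step: step 4

Remark: the sense of induction is assigned by analogy. (S)-Biaryl diphosphines on rhodium give (S)-3-arylcyclohexanones, and the same face maps onto 2S here. If a test run showed the other sense, the (R)-ligand would be used.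
Remark: 7-hydroxychromone, 4-hydroxyphenylboronic acid and prenylBpin are taken as commercial.

Step 1
Reactants: 1 7-hydroxy-4H-chromen-4-one (7-hydroxychromone)
Product: 3 7-hydroxy-6,8-diiodo-4H-chromen-4-one, via 7-hydroxy-8-iodo-4H-chromen-4-one 2 (not isolated)
Conditions: NIS (2.2 equiv), CF3CO2H (0.3 equiv), MeCN, 0 °C to rt, 6 h, dark; aq Na2S2O3
Reagents that add atoms: N-iodosuccinimide (NIS), O=C1CCC(=O)N1I
Why: Electrophilic aromatic iodination, in which the 7-OH directs to its two ortho carbons, C8 first and then C6, while C5 is meta to it and C3 of the vinylogous ester in ring C is far less nucleophilic than the phenol ring.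

Step 2
Reactants: 3 7-hydroxy-6,8-diiodo-4H-chromen-4-one
Product: 4 6,8-diiodo-7-(methoxymethoxy)-4H-chromen-4-one
Conditions: MOMCl (1.5 equiv), K2CO3 (2 equiv), acetone, 0 °C to rt, 4 h
Reagents that add atoms: chloromethyl methyl ether (MOMCl), COCCl
Why: Phenol O-alkylation (MOM protection), in which the acidic 7-OH is ionised by carbonate and the small MOMCl fits between the iodine atoms, the acetal being chosen because it withstands the aqueous base of step 3 and keeps the chromone from becoming an unreactive phenoxide in step 4.

Step 3
Reactants: 4 6,8-diiodo-7-(methoxymethoxy)-4H-chromen-4-one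
Product: 6 7-(methoxymethoxy)-6,8-bis(3-methylbut-2-en-1-yl)-4H-chromen-4-one, via 8-iodo-7-(methoxymethoxy)-6-(3-methylbut-2-en-1-yl)-4H-chromen-4-one 5 (not isolated)
Conditions: prenylBpin (3 equiv), PdCl2(IPent)(3-chloropyridine) (4 mol %; IPent = 1,3-bis[2,6-di(pentan-3-yl)phenyl]imidazol-2-ylidene), K3PO4 (3 M aq, 6 equiv), THF, 60 °C, 12 h, Ar
Reagents that add atoms: 3-methylbut-2-en-1-ylboronic acid pinacol ester (prenylBpin), CC(C)=CCB1OC(C)(C)C(C)(C)O1
Why: Twofold Suzuki–Miyaura coupling of an allylboronate, in which the very bulky carbene ligand on palladium lets the aryl(allyl)palladium intermediate settle on the primary σ-allyl form before reductive elimination, so that each aryl carbon should bond to the CH2 terminus (linear prenyl), the less hindered C6–I bond should react first, and phosphate instead of hydroxide spares ring C.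

Step 4
Reactants: 6 7-(methoxymethoxy)-6,8-bis(3-methylbut-2-en-1-yl)-4H-chromen-4-one, 7 4-hydroxyphenylboronic acid
Product: 8 (2S)-2-(4-hydroxyphenyl)-7-(methoxymethoxy)-6,8-bis(3-methylbut-2-en-1-yl)-2,3-dihydro-4H-chromen-4-one
Conditions: [Rh(OH)(cod)]2 (2.5 mol %), (S)-MeO-F12-BIPHEP [(S)-6,6'-dimethoxy-2,2'-bis{bis(3,4,5-trifluorophenyl)phosphino}biphenyl] (5.5 mol %), 7 (3 equiv, in three portions), 1,4-dioxane/H2O (10:1), 40 °C, 10 h, Ar, no added base
Reagents that add atoms: none
Why: Hayashi–Miyaura asymmetric 1,4-addition: the hydroxo complex of monovalent rhodium transmetalates with 7 to an aryl-rhodium, the C2=C3 bond of 6 inserts into the Rh–aryl bond with the aryl group going to C2, and water protonates the oxa-π-allyl rhodium enolate at C3, which frees 8 and returns the hydroxo complex. The closest known reaction type is this same rhodium-catalysed addition of arylboronic acids to chromones with electron-poor biaryl diphosphines, which gives flavanones. No ring is closed in this step, ring C being present in 6, so no mode of closure has to be chosen and the reversible oxa-Michael closure is never used. The one new stereocenter, C2, is set by the ligand: its P-aryl groups shield one face of the flat, rhodium-bound chromone, and the (S)-ligand should deliver ring B to the face that gives 2S, the sense in which (S)-biaryl diphosphines give (S)-3-arylcyclohexanones. The step needs 1,4- and not 1,2-addition (the C4 carbonyl is a vinylogous ester in 6 and a donor-substituted aryl ketone in 8), no reaction at the prenyl groups (unactivated trisubstituted alkenes do not insert into Rh–aryl bonds) and no loss of ee (without added base and at 40 °C the retro-oxa-Michael opening of 8 should not start). The electron-poor ligand speeds up insertion so that the donor-substituted chromone can compete with protodeboronation of 7, and the MOM ether keeps the 7-oxygen from becoming a phenoxide.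

Step 5
Reactants: 8 (2S)-2-(4-hydroxyphenyl)-7-(methoxymethoxy)-6,8-bis(3-methylbut-2-en-1-yl)-2,3-dihydro-4H-chromen-4-one
Product: 9 (2S)-7-hydroxy-2-(4-hydroxyphenyl)-6,8-bis(3-methylbut-2-en-1-yl)-2,3-dihydro-4H-chromen-4-one
Conditions: 3 M aq HCl/MeOH (1:5), 40 °C, 1.5 h; NaHCO3 to pH 6
Reagents that add atoms: none
Why: Acid-catalysed acetal methanolysis (MOM cleavage), in which C2 is configurationally safe because flavanone racemisation runs through base-induced ring opening, and short exposure to dilute acid should leave the prenyl groups uncyclised.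

**Compound list**
1 | 7-hydroxy-4H-chromen-4-one | Oc1ccc2c(c1)OC=CC2=O | starting material
2 | 7-hydroxy-8-iodo-4H-chromen-4-one (not isolated) | Oc1ccc2c(c1I)OC=CC2=O | intermediate
3 | 7-hydroxy-6,8-diiodo-4H-chromen-4-one | Oc1c(I)cc2c(c1I)OC=CC2=O | intermediate
4 | 6,8-diiodo-7-(methoxymethoxy)-4H-chromen-4-one | COCOc1c(I)cc2c(c1I)OC=CC2=O | intermediate
5 | 8-iodo-7-(methoxymethoxy)-6-(3-methylbut-2-en-1-yl)-4H-chromen-4-one (not isolated) | COCOc1c(CC=C(C)C)cc2c(c1I)OC=CC2=O | intermediate
6 | 7-(methoxymethoxy)-6,8-bis(3-methylbut-2-en-1-yl)-4H-chromen-4-one | CC(C)=CCc1cc2c(c(CC=C(C)C)c1OCOC)OC=CC2=O | intermediate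
7 | 4-hydroxyphenylboronic acid | OB(O)c1ccc(O)cc1 | starting material
8 | (2S)-2-(4-hydroxyphenyl)-7-(methoxymethoxy)-6,8-bis(3-methylbut-2-en-1-yl)-2,3-dihydro-4H-chromen-4-one | CC(C)=CCc1cc2c(c(CC=C(C)C)c1OCOC)O[C@H](c1ccc(O)cc1)CC2=O | intermediate
9 | (2S)-7-hydroxy-2-(4-hydroxyphenyl)-6,8-bis(3-methylbut-2-en-1-yl)-2,3-dihydro-4H-chromen-4-one | CC(C)=CCc1cc2c(c(CC=C(C)C)c1O)O[C@H](c1ccc(O)cc1)CC2=O | target

Total step count: 5. Longest linear sequence: 5 steps (1 to 9).

**Steps most likely to fail**

Step 4. Aryl transfer to the donor-substituted chromone, which carries a prenyl group next to the ring oxygen, may be slower than protodeboronation of the electron-rich boronic acid, or the two faces may be told apart poorly. The fallback sets out from diiodide 4 and reverses the order of events. Compound 4, a more electrophilic acceptor without alkenes, would take up 7 under cationic divalent palladium catalysis. The conditions would be Pd(OCOCF3)2, t-BuPyOx (4-tert-butyl-2-(pyridin-2-yl)-4,5-dihydrooxazole, in the enantiomeric form that leads to 2S), NH4PF6, H2O, 1,2-dichloroethane, 60 °C. No zerovalent palladium lies on that cycle, so the C–I bonds should stay, and the product would be (2S)-2-(4-hydroxyphenyl)-6,8-diiodo-7-(methoxymethoxy)-2,3-dihydro-4H-chromen-4-one F1. A twofold Stille coupling with tributyl(3-methylbut-2-en-1-yl)stannane (Pd(PPh3)4, DMF, 80 °C) needs no base and so should not open ring C. It would place both prenyl groups and come back to the route at 8.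

Step 3. Reductive elimination may take place at the tertiary terminus of the allyl group (reverse-prenyl isomers), the second coupling at the hindered C8–I bond may stall, or the aqueous base may open ring C. The fallback sets out from 4. A twofold Suzuki–Miyaura coupling with allylboronic acid pinacol ester (Pd(PPh3)4, CsF, THF, 65 °C) has two identical allyl termini and needs no hydroxide. It would give 6,8-diallyl-7-(methoxymethoxy)-4H-chromen-4-one F2. Cross-metathesis with 2-methylbut-2-ene (second-generation Grubbs catalyst RuCl2(=CHPh)(PCy3)(H2IMes), CH2Cl2, 40 °C) would then turn both allyl groups into prenyl groups with loss of propene and come back at 6. The C2=C3 bond, an electron-poor part of the pyranone, should not take part.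

Step 5. During acetal cleavage the freed 7-OH may add under acid catalysis to a neighbouring prenyl double bond (2,2-dimethylchroman formation), or the prenyl groups may take up methanol. The fallback is an acid-free end game with a silyl ether and sets out from 3. The silyl group is put on only after the coupling, because an aryl silyl ether between two iodine atoms would not survive aqueous phosphate. The potassium phenoxide of 3 would be coupled as in step 3 to 7-hydroxy-6,8-bis(3-methylbut-2-en-1-yl)-4H-chromen-4-one F3. Silylation (TBSCl, imidazole, DMF) would give 7-(tert-butyldimethylsilyloxy)-6,8-bis(3-methylbut-2-en-1-yl)-4H-chromen-4-one F4. Arylation with 7 as in step 4 would give (2S)-7-(tert-butyldimethylsilyloxy)-2-(4-hydroxyphenyl)-6,8-bis(3-methylbut-2-en-1-yl)-2,3-dihydro-4H-chromen-4-one F5. Desilylation with Bu4NF buffered with AcOH (THF, 0 °C) would come back to the route at 9.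

**Further compounds**
F1 | step 4 | (2S)-2-(4-hydroxyphenyl)-6,8-diiodo-7-(methoxymethoxy)-2,3-dihydro-4H-chromen-4-one | COCOc1c(I)cc2c(c1I)O[C@H](c1ccc(O)cc1)CC2=O
F2 | step 3 | 6,8-diallyl-7-(methoxymethoxy)-4H-chromen-4-one | COCOc1c(CC=C)cc2c(c1CC=C)OC=CC2=O
F3 | step 5 | 7-hydroxy-6,8-bis(3-methylbut-2-en-1-yl)-4H-chromen-4-one | CC(C)=CCc1cc2c(c(CC=C(C)C)c1O)OC=CC2=O
F4 | step 5 | 7-(tert-butyldimethylsilyloxy)-6,8-bis(3-methylbut-2-en-1-yl)-4H-chromen-4-one | CC(C)=CCc1cc2c(c(CC=C(C)C)c1O[Si](C)(C)C(C)(C)C)OC=CC2=O
F5 | step 5 | (2S)-7-(tert-butyldimethylsilyloxy)-2-(4-hydroxyphenyl)-6,8-bis(3-methylbut-2-en-1-yl)-2,3-dihydro-4H-chromen-4-one | CC(C)=CCc1cc2c(c(CC=C(C)C)c1O[Si](C)(C)C(C)(C)C)O[C@H](c1ccc(O)cc1)CC2=O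
A1 | direct plan | 2,4-dihydroxyacetophenone | CC(=O)c1ccc(O)cc1O
A2 | direct plan | 1-(3,5-diallyl-2,4-dihydroxyphenyl)ethan-1-one | CC(=O)c1cc(CC=C)c(O)c(CC=C)c1O
A3 | direct plan | 1-[2-hydroxy-4-(methoxymethoxy)-3,5-bis(3-methylbut-2-en-1-yl)phenyl]ethan-1-one | CC(=O)c1cc(CC=C(C)C)c(OCOC)c(CC=C(C)C)c1O
A4 | direct plan | 4-(methoxymethoxy)benzaldehyde | COCOc1ccc(C=O)cc1
A5 | direct plan | (E)-2'-hydroxy-4,4'-bis(methoxymethoxy)-3',5'-diprenylchalcone | COCOc1ccc(/C=C/C(=O)c2cc(CC=C(C)C)c(OCOC)c(CC=C(C)C)c2O)cc1
A6 | direct plan | racemic 7,4'-bis(methoxymethoxy)-6,8-diprenylflavanone | CC(C)=CCc1cc2c(c(CC=C(C)C)c1OCOC)OC(c1ccc(OCOC)cc1)CC2=O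
A7 | direct plan | (2S)-7,4'-bis(methoxymethoxy)-6,8-diprenylflavanone | CC(C)=CCc1cc2c(c(CC=C(C)C)c1OCOC)O[C@H](c1ccc(OCOC)cc1)CC2=O
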